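The readings are simulated for substances that don't exist; the scatter is artificial.

Beta carries a small charge of first nucleophile, 0.330 equiv, so I ask first whether the substrate waits for that reagent.

| flask | substrate | first nucleophile | gas | temperature | remark | time |
|---|---|---|---|---|---|---|
| elm | 0.24 M | 1.3 equiv | 69 mM (held) | 55 °C | run made earlier |  |
| birch | 1.4 M | 1.3 equiv | 69 mM (held) | 90 °C | run made earlier |  |
| ash | 0.30 M | 1.1 equiv | 69 mM (held) | 55 °C | run made earlier |  |
| delta | 0.20 M | 2.60 equiv | 69 mM (held) | 80 °C |  | 2.5 min |
| beta | 0.30 M | 0.330 equiv | 69 mM (held) | 60 °C |  | 2.5 min |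
| gamma | 1.0 M | 1.30 equiv | 69 mM (held) | 80 °C |  | 2.5 min |
| epsilon | 0.30 M | 2.00 equiv | 69 mM (held) | 120 °C |  | 2.5 min |
| eta | 0.30 M | 1.30 equiv | 69 mM (held) | 80 °C |  | 2.5 min |
| theta | 0.60 M | 0.430 equiv | 69 mM (held) | 80 °C |  | 2.5 min |

- elm (time / min: target / %, substrate / %): 1.33: 0.9, 95.5; 3.00: 0.3, 91.4; 5.00: 0.7, 86.3; 6.00: 0.1, 83.9; 8.00: 0.3, 78.3
- birch (time / s: target / %, substrate / %): 10.0: 10.0, 88.2; 12.0: 10.7, 85.2; 20.0: 19.2, 76.4; 30.0: 25.2, 67.1; 60.0: 41.5, 45.1; 90.0: 50.8, 30.0
- ash (time / min: target / %, substrate / %): 0.667: 0.9, 98.8; 1.33: 0, 97.0; 2.50: 0.2, 93.5; 5.00: 0, 86.9; 8.00: 0, 78.5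

(each reading ± 0.5 percentage points)

* ranking by amount of target, in percent of the substrate charged, from high to low, at 2.5 min (delta / beta / gamma / epsilon / eta / theta)
* the amount of target, in percent of the substrate charged of the flask you put first, at 2.5 min
* the amount of target, in percent of the substrate charged of the flask you put last, at 2.5 min

- the analysis behind the earlier runs scatters by 0.5 percentage points, standard deviation
- at the start none of the gas is in solution

If a substrate falls by a first-order step with rate constant k, the fraction left after time t is exp(−kt), so k is ln(1/left) divided by t. The ash run leaves 78.5 % after 8.00 min, which reads as 0.0303 /min. The elm run has other charges, 0.24 M and 1.3 equiv, yet it reads 0.0306 /min. In the birch run k reads 0.798 /min at 30.0 s and 0.803 /min at 90.0 s, while target climbs from 25.2 % to 50.8 %. So I freeze k as a function of temperature and let the charges drop out.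

Drawing ln k straight between 55 °C and 90 °C gives 0.315 /min at 80 °C. That leaves 45.5 % of the substrate at 2.5 min. This clock fraction, the part of the charge not yet turned at a given time and temperature, I hold equal in delta, gamma, eta and theta.

Target is then a share of what has turned. The birch run, at 1.4 M, reads a share of 72.6 %, but the ash run, at 0.30 M, reads 0 % of target at its last point. These two runs differ in temperature as well as in substrate charge, so they cannot separate the two. For the four flasks at 80 °C I therefore only guess that the share rises with the substrate charge, and on that guess I rank gamma, theta, eta, delta. Birch's share put on gamma gives about 39.6 %. Beta comes last, with 11.4 % turned at 60 °C and ash's substrate charge. Epsilon I cannot place: its half-life of 3.12 s is far shorter than 2.5 min, so the clock runs out and says nothing of the share.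

The forecast ranks epsilon > gamma > delta > eta > theta > beta, with 64 % at the top and 0.25 % at the bottom. It rests on “rate-limiting unimolecular formation of a reactive intermediate”. It puts epsilon first, where I leave epsilon unplaced, and it has delta, eta, theta in the reverse of my order.

The flasks give gamma > theta > eta > delta > epsilon > beta: gamma 36.8 %, epsilon 8.48 %, beta 0.324 %.

    first nucleophile + intermediate → target (k = 9.97 /M/s, Ea = 48.0 kJ/mol)
    substrate → intermediate (k = 0.00552 /s, Ea = 93.0 kJ/mol)
    second nucleophile + target → over-reaction product (k = 0.219 /M/s, Ea = 46.0 kJ/mol)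
    gas ⇌ second nucleophile, rate k4*(csat - [second nucleophile]) (kL = 0.0106 /s)
    second nucleophile + intermediate → other capture product (k = 1470 /M/s, Ea = 42.0 kJ/mol)
    intermediate → solvolysis product (k = 2.59 /s, Ea = 91.0 kJ/mol)
    (constants at 80 °C)

In gamma the intermediate has a half-life of 0.27 s by solvolysis alone, far shorter than the 2.1 min of the substrate. The turning of substrate into intermediate is the rate-limiting step there, and the intermediate stands at 0.0161 % at 2.50 min. Gamma holds 43.7 % of substrate against my clock fraction of 45.5 %. A flask like beta kept at 85 °C reckons the same way to 28.5 % left, and it holds 27.6 % of substrate.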